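The numbers were drawn at random within sensible limits; the flask was simulated.

I took the constants below as given, with the flask and the questions beside them.

    gas phase ⇌ dissolved gas, rate k1*(csat - [dissolved gas]) (k1 = 1.9 h⁻¹, csat = 1.2 mM)
    substrate + dissolved gas + free catalyst → free catalyst + product (k2 = 1.3 × 10⁷ M⁻² h⁻¹)
    2 free catalyst ⇌ resting dimer, settled at all times (K3 = 3.2 × 10⁶ M⁻¹)
    free catalyst → spent catalyst (k4 = 0.14 h⁻¹)

substrate 20 mM; gas phase 1.2 mM (held); free catalyst 54 µM; time 2.0 h

- for a step with 2 of a species take k times the square, and two of it per event
- at the start none of the gas is dissolved
- run time (flask): 2.0 h

* how much product there is at 2.0 h, in percent of the substrate charged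
* the change that raises the amount of product at 2.0 h, in percent of the substrate charged most ("none" if none brings more than 2 percentage points) (south-east / west / north / none)
* amount of product at 2.0 h, in percent of the substrate charged, after north

- south-east: doubling the amount of free catalyst, all else as stated
- west: doubling the transfer coefficient of step 1, all else as stated
- north: doubling the saturation concentration of gas phase, all else as stated

Two numbers did not go together. With the catalyst as charged, the turnover step would halve the dissolved gas in 3.0 min, faster than the 21.9 min half-time of the transfer step. The flask therefore looked limited by transfer, which could deliver at most 22.8 % of the substrate into a solution kept empty. But the pairing constant times the charged catalyst was 170.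

I solved the catalyst balance at the start, free catalyst plus twice the dimer, and got c(free catalyst) = 2.83 µM. Nearly all of the catalyst sat in the resting dimer, its resting state. Decay of the free form took hardly any of the catalyst by 2.0 h, so I held c(free catalyst) at that balance value, and I held c(substrate) at its charge.

That gave 0.735 h⁻¹ for κ, the drain constant, the turnover constant times c(substrate) times c(free catalyst), a pseudo-first-order constant for the dissolved gas. This drain was slower than the transfer coefficient of 1.9 h⁻¹. The gas then rose at λ, the transfer coefficient plus κ, or 2.64 h⁻¹, towards a plateau of 0.865 mM. Integrating κ times that curve gave product as κ times the plateau times the time less a lag of 0.378 h. This came to 5.16 % of the substrate.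

I then reckoned each change. Doubling the saturation concentration gave 10.3 %. West gained 1.4 percentage points. South-east gained 1.6 points. I chose north.

The forecast gave 5 %, north and 9.9 %, slightly below my two yields, holding that “Nearly all the catalyst sits in the dimer”. The simulation gave 5.03 %, and 9.86 % after north, whose gain was 4.8 points, against 1.5 points for south-east and 1.3 points for west.

I carried κ unchanged to the neighbouring flask, the same charge read at 30 min. For it, κ and λ gave c(dissolved gas) = 0.634 mM, a lag of 0.278 h and product of 0.707 %. That neighbouring flask read 0.634 mM dissolved gas and 0.703 % product.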